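Late in a run the target stands while the background goes on: in red, between 15.0 h and 40.0 h, it slips from 13.9% to 12.9% while starting material falls from 52.5% to 38.6%. What a flask ends with is therefore made early, and the early readings are where to look.

| flask | starting material | reagent | free catalyst | temperature | remark | time |
|---|---|---|---|---|---|---|
| red | 2 M | 0.74 equiv | 5 mol% | 20 °C | run made earlier |  |
| amber | 2 M | 1.1 equiv | 2.5 mol% | 32 °C | run made earlier |  |
| north-east | 2.0 M | 1.10 equiv | 5 mol% |  | at 25 °C until 5.0 h, from then on at 40 °C | 15 h |
| east | 2.0 M | 1.10 equiv | 5 mol% | 40 °C |  | 15 h |
| south-east | 2.0 M | 1.10 equiv | 5 mol% | 25 °C |  | 15 h |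

| run | time / h | target / % | starting material / % |
|---|---|---|---|
| red | 4.00 | 15.0 | 69.5 |
| red | 8.00 | 16.1 | 61.6 |
| red | 15.0 | 13.9 | 52.5 |
| red | 40.0 | 12.9 | 38.6 |
| amber | 4.00 | 7.8 | 45.0 |
| amber | 8.00 | 8.3 | 29.3 |
| amber | 12.0 | 6.6 | 20.5 |
| amber | 15.0 | 6.8 | 16.8 |

(each reading ± 0.5 percentage points)

- steps that have been proposed: starting material + reagent -> uncatalysed product; free catalyst -> spent catalyst B; starting material + reagent + free catalyst <-> target + free catalyst; free catalyst + target -> spent catalyst A

- the flask that comes out highest in amount of target, in percent of the starting material charged, or "all alike" when all lie within 1.5 percentage points (north-east / east / south-east / all alike)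
- target at the end, in percent of the starting material charged, north-east
- target at the end, in percent of the starting material charged, east
- target at the end, in percent of the starting material charged, south-east

The bench rule is to count turnovers, peak target over catalyst loading. Red gives 3.22 and amber 3.32, so you would expect about 16.1% from every new flask. But amber had 1.49 times red's reagent and a hotter bath, so the equal counts look like a cancellation, and the rule says nothing about temperature.

The target step is written as running both ways, so while the catalyst works, target may stand near balance with what feeds it, c(target) close to a constant times c(starting material) times c(reagent). Loading does not enter such a balance. I therefore read c(target)/c(starting material) at 4.00 h, which I call the holding ratio: red gives 0.216 and amber 0.173. Red had less reagent, so I assume its ratio grows with the charge, by 1.49, to 0.321. Between 20 °C and 32 °C the ratio then drops by a factor of 1.85, and that factor is the border of the turnover rule.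

Carrying the same factor per degree, the holding ratio, target over starting material at the first reading with 1.10 equiv of reagent, comes at 25 °C to 0.248 and at 40 °C to 0.115.

My reckoning multiplies the holding ratio by the starting material standing when target stops rising, which I take as the 8.00 h reading, the highest target read in red and in amber. For south-east, whose temperature lies between the two runs', I take the geometric mean of their readings then, 42.5%, which gives 10.5%. For east I take amber's 29.3%, which gives 3.37%. North-east, cold first and hot later, I put at their geometric mean, 5.96%.

The forecast names south-east, with 15% for north-east, 11% for east and 17.5% for south-east, holding that “catalyst death and reversal outpace catalysis as temperature rises”.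

The flasks give 7.41% in north-east, 3.73% in east and 12.5% in south-east, so south-east comes out highest.

    starting material + reagent → uncatalysed product (k = 0.0639 M⁻¹ h⁻¹, Ea = 70.0 kJ mol⁻¹)
    free catalyst → spent catalyst B (k = 0.242 h⁻¹, Ea = 93.0 kJ mol⁻¹)
    starting material + reagent + free catalyst ⇌ target + free catalyst, rate k3*[starting material]*[reagent]*[free catalyst] forward; the back reaction follows from the equilibrium constant (K = 0.190 M⁻¹, k = 1.22 M⁻² h⁻¹, Ea = 44.0 kJ mol⁻¹, ΔH = −74.0 kJ mol⁻¹)
    free catalyst + target → spent catalyst A (k = 0.160 M⁻¹ h⁻¹, Ea = 75.0 kJ mol⁻¹)
    (constants at 25 °C)

East holds 0.298 of south-east's target, beside the 0.321 that the holding ratio gave. With the back reaction of target struck out, east ends at 20.0% instead of 3.73%, the largest single effect of the three tried. North-east, read at 4.0 h while still at 25 °C, holds 15.8% target to 55.1% starting material, a holding ratio of 0.287 against the carried 0.248.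

(The earlier runs and the new flask are simulated from invented constants; scatter was added.)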